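**Plan**

- Retrosynthesis: the hydroquinone is taken back to its 5,8-quinone. The pyran is then cut at C4–C4a and at O1–C2, giving 2-hydroxy-5-methoxy-1,4-benzoquinone and a C15 (E)-enal. The enal goes back to a terminal alkyne, and the alkyne/ring-ketone pair is the fragmentation product of a bicyclic epoxy enone made from 2,6-dimethylcyclohexanone and methyl vinyl ketone.
- Enabling feature: chromene C4a lies between the oxygen-bearing carbons C5 and C8a, and C5/C8 are a para-dioxygenated pair. At the quinone level C4a is therefore the enolic carbon of a vinylogous acid: it condenses with the enal carbonyl, and the C8a oxygen closes the pyran by oxa-6π.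
- Forward order: cyclohexane ring with its quaternary carbon (Michael addition), temporary ring B (aldol condensation) and its cleavage to ketone plus alkyne, methylenation, chain growth to the enal, pyran ring last, aromatisation by quinone reduction at the very end.
- Stereochemistry: the ring quaternary centre comes from an (S)-1-phenylethylamine imine. The secondary methyl centre is set by equilibration inside temporary ring B (equatorial, trans to the angular methyl) and frozen when ring B is opened. The (E)-alkene comes from syn-carboalumination, and chromene C2 from the chiral acid in the annulation.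

Key step: step 10

Assumption: the sense of induction of the chiral acid in step 10 cannot be predicted with certainty; the (R)-acid is written, and its mirror image is used instead if that is the one that gives the (2S) series.

**Route**

Step 1
Reactants: 1 2,6-dimethylcyclohexanone; 2 (S)-1-phenylethylamine
Product: 3 (1S)-N-(2,6-dimethylcyclohexylidene)-1-phenylethan-1-amine
Conditions: TsOH·H2O (cat.), toluene, reflux, Dean–Stark
Reagents that add atoms: none
Why: Acid-catalysed imine condensation with azeotropic removal of water; both diastereomers of 1 feed one pool of interconverting imine/enamine tautomers, so no ring stereocentre is fixed yet.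

Step 2
Reactants: 3 (1S)-N-(2,6-dimethylcyclohexylidene)-1-phenylethan-1-amine; 4 methyl vinyl ketone
Product: 6 (2R,6S)-2,6-dimethyl-2-(3-oxobutyl)cyclohexan-1-one, via imine adduct 5 (not isolated)
Conditions: THF, 40 °C; then 20% aq AcOH, rt
Reagents that add atoms: water, O
Why: Deracemising asymmetric Michael addition of the secondary enamine tautomer of a chiral imine (chair-like aza-ene transition state with internal N–H transfer), in which the phenylethyl group shields one face and should set the quaternary centre as (R) as in the 2-methylcyclohexanone case, while C6 is only provisional (attack anti to a pseudoaxial 6-methyl should give the cis-dimethyl isomer drawn) and is corrected in step 3.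

Step 3
Reactants: 6 (2R,6S)-2,6-dimethyl-2-(3-oxobutyl)cyclohexan-1-one
Product: 7 (4aR,8R)-4a,8-dimethyl-4,4a,5,6,7,8-hexahydronaphthalen-2(3H)-one
Conditions: NaOMe (0.3 equiv), MeOH, 60 °C
Reagents that add atoms: none
Why: Intramolecular aldol condensation (ring closure of a Robinson annulation) builds temporary ring B, and under the same conditions the γ-carbon C8 should equilibrate through the dienolate to the equatorial methyl, trans to the axial angular methyl (the 6β-to-6α epimerisation known for steroidal 4-en-3-ones), so either C6 epimer of 6 converges on one octalone.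

Step 4
Reactants: 7 (4aR,8R)-4a,8-dimethyl-4,4a,5,6,7,8-hexahydronaphthalen-2(3H)-one
Product: 8 (1S,4aR,8R,8aS)-1,8a-epoxy-4a,8-dimethyloctahydronaphthalen-2(1H)-one
Conditions: 30% H2O2, NaOH (cat.), MeOH, 0 °C to rt
Reagents that add atoms: hydrogen peroxide, OO
Why: Weitz–Scheffer nucleophilic epoxidation of the enone, expected syn to the angular methyl by analogy with steroidal enones, although the face is immaterial because both epoxide carbons lose their configuration in step 5.

Step 5
Reactants: 8 (1S,4aR,8R,8aS)-1,8a-epoxy-4a,8-dimethyloctahydronaphthalen-2(1H)-one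
Product: 10 (2R,6R)-2-(but-3-yn-1-yl)-2,6-dimethylcyclohexan-1-one, via tosylhydrazone 9 (not isolated)
Conditions: TsNHNH2, AcOH/CH2Cl2 1:1, −20 °C to rt
Reagents that add atoms: none
Why: Eschenmoser–Tanabe fragmentation: the epoxy tosylhydrazone opens, expels sulfinate and N2 and cleaves the C1–C8a bond of ring B to a ring ketone and a terminal alkyne, under mildly acidic, non-enolising conditions that leave both ring stereocentres (now trans-dimethyl) untouched.

Step 6
Reactants: 10 (2R,6R)-2-(but-3-yn-1-yl)-2,6-dimethylcyclohexan-1-one
Product: 11 (1R,3R)-1-(but-3-yn-1-yl)-1,3-dimethyl-2-methylidenecyclohexane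
Conditions: Zn, CH2Br2, TiCl4, THF/CH2Cl2, 0 °C to rt
Reagents that add atoms: dibromomethane, BrCBr
Why: Takai–Lombardo methylenation, chosen because the gem-dimetallic reagent is non-basic and should not epimerise the methyl-bearing centre next to the ketone; no new stereocentre.

Step 7
Reactants: 11 (1R,3R)-1-(but-3-yn-1-yl)-1,3-dimethyl-2-methylidenecyclohexane
Product: 14 (2E)-5-[(1R,3R)-1,3-dimethyl-2-methylidenecyclohexyl]-3-methylpent-2-en-1-ol, via vinylalane 12 (not isolated), via lithium alanate 13 (not isolated)
Conditions: AlMe3 (3 equiv), Cp2ZrCl2 (0.25 equiv), CH2Cl2, 0 °C to rt; then n-BuLi, THF, −78 °C; (CH2O)n, −78 °C to rt; 1 M HCl work-up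
Reagents that add atoms: trimethylaluminium, C[Al](C)C; formaldehyde (as paraformaldehyde), C=O
Why: Negishi zirconium-catalysed syn-carboalumination places methyl on the internal and aluminium on the terminal alkyne carbon, and hydroxymethylation of the derived alanate with retention fixes the (E)-trisubstituted alkene, the 1,1-disubstituted exocyclic alkene being inert.

Step 8
Reactants: 14 (2E)-5-[(1R,3R)-1,3-dimethyl-2-methylidenecyclohexyl]-3-methylpent-2-en-1-ol
Product: 15 (2E)-5-[(1R,3R)-1,3-dimethyl-2-methylidenecyclohexyl]-3-methylpent-2-enal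
Conditions: MnO2, CH2Cl2, rt
Reagents that add atoms: none
Why: Chemoselective allylic alcohol oxidation on the MnO2 surface, which should proceed without E/Z isomerisation or over-oxidation.

Step 9
Reactants: 16 2,5-dimethoxy-1,4-benzoquinone
Product: 17 2-hydroxy-5-methoxy-1,4-benzoquinone
Conditions: NaOH (1.1 equiv), THF/H2O, 0 °C to rt; then 1 M HCl
Reagents that add atoms: sodium hydroxide, [Na+].[OH-]
Why: Vinylogous ester saponification by addition–elimination, which should stop after one methoxy group because the resulting hydroxyquinone anion is deactivated toward a second attack.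

Step 10
Reactants: 15 (2E)-5-[(1R,3R)-1,3-dimethyl-2-methylidenecyclohexyl]-3-methylpent-2-enal; 17 2-hydroxy-5-methoxy-1,4-benzoquinone
Product: 19 (2S)-2-{2-[(1R,3R)-1,3-dimethyl-2-methylidenecyclohexyl]ethyl}-6-methoxy-2-methyl-2H-chromene-5,8-dione, via oxatriene 18 (not isolated)
Conditions: (R)-3,3′-bis(2,4,6-triisopropylphenyl)-1,1′-binaphthalene-2,2′-diyl N-triflylphosphoramide (10 mol%), 17 (1.2 equiv), 4 Å MS, toluene, −40 to 0 °C, dark
Reagents that add atoms: none
Why: Proposed new method: the chiral acid should promote C-hydroxyalkylation of vinylogous acid 17 at C3 by the aldehyde of 15 and then ionise the carbinol to the O-protonated form of oxatriene 18, held as a contact ion pair with the chiral phosphoramide anion, which closes to the pyran. The closest known reaction types are the amine-salt- or acid-mediated Knoevenagel/oxa-6π annulation of 2-hydroxy-1,4-quinones with β,β-disubstituted enals (no induction) and the chiral N-triflylphosphoramide-catalysed contact-ion-pair cyclisation of ortho-hydroxyaryl allyl cations to 2,2-disubstituted 2H-chromenes; their merger on a hydroxyquinone with an all-alkyl terminus is the new element. The pyran ring closes by a disrotatory oxa-6π electrocyclisation, formally a 6-endo attack of the C2 oxygen of the quinone on the tertiary allyl-cation terminus, after the condensation has made the C–C bond to C3. The new quaternary stereocentre is under catalyst control alone: the (E)-geometry of 15 places methyl inside and the side chain outside, so the helical sense of closure imposed by the hydrogen-bonded anion becomes one configuration at C2, and the ring stereocentres are too remote to interfere. The step needs 1,2- instead of 1,4-addition (secured by the β,β-disubstituted enal), reaction at C3 only (the one enolic carbon, flanked by the C2 hydroxyl and the C4 carbonyl), and closure through the C2 oxygen and not the C4 oxygen (secured by reversible closure under acid and the greater stability of the 2,5-dioxygenated para-quinone over the ortho-quinone). Low temperature and low acid loading are relied on to spare the exocyclic methylene.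

Step 11
Reactants: 19 (2S)-2-{2-[(1R,3R)-1,3-dimethyl-2-methylidenecyclohexyl]ethyl}-6-methoxy-2-methyl-2H-chromene-5,8-dione
Product: 20 (2S)-2-{2-[(1R,3R)-1,3-dimethyl-2-methylidenecyclohexyl]ethyl}-6-methoxy-2-methyl-2H-chromene-5,8-diol
Conditions: Na2S2O4, EtOAc/H2O (degassed), rt, argon, dark
Reagents that add atoms: none
Why: Dithionite reduction of the quinone to the hydroquinone (late aromatisation), which touches neither alkene nor any stereocentre and turns the pyranoquinone into a chromene that no longer ring-opens thermally.

**Compound list**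

1 | 2,6-dimethylcyclohexanone (cis/trans mixture) | CC1CCCC(C)C1=O | starting material
2 | (S)-1-phenylethylamine | C[C@H](N)c1ccccc1 | starting material
3 | (1S)-N-(2,6-dimethylcyclohexylidene)-1-phenylethan-1-amine (ring diastereomers) | C[C@H](N=C1C(C)CCCC1C)c1ccccc1 | intermediate
4 | methyl vinyl ketone (but-3-en-2-one) | CC(=O)C=C | starting material
5 | 4-[(1R,3S)-1,3-dimethyl-2-{[(1S)-1-phenylethyl]imino}cyclohexyl]butan-2-one (not isolated) | C[C@H](N=C1[C@@H](C)CCC[C@]1(C)CCC(C)=O)c1ccccc1 | intermediate
6 | (2R,6S)-2,6-dimethyl-2-(3-oxobutyl)cyclohexan-1-one (its 6-epimer may accompany it; both converge in step 3) | O=C1[C@@H](C)CCC[C@]1(C)CCC(C)=O | intermediate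
7 | (4aR,8R)-4a,8-dimethyl-4,4a,5,6,7,8-hexahydronaphthalen-2(3H)-one | O=C2C=C1[C@H](C)CCC[C@]1(C)CC2 | intermediate
8 | (1S,4aR,8R,8aS)-1,8a-epoxy-4a,8-dimethyloctahydronaphthalen-2(1H)-one (oxygen syn to the angular methyl; the anti epoxide would fragment to the same product) | O=C2[C@H]3O[C@]31[C@H](C)CCC[C@]1(C)CC2 | intermediate
9 | 4-methylbenzenesulfonylhydrazone of epoxy ketone 8 (not isolated) | Cc1ccc(cc1)S(=O)(=O)NN=C2[C@H]3O[C@]31[C@H](C)CCC[C@]1(C)CC2 | intermediate
10 | (2R,6R)-2-(but-3-yn-1-yl)-2,6-dimethylcyclohexan-1-one | O=C1[C@H](C)CCC[C@]1(C)CCC#C | intermediate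
11 | (1R,3R)-1-(but-3-yn-1-yl)-1,3-dimethyl-2-methylidenecyclohexane | C=C1[C@H](C)CCC[C@]1(C)CCC#C | intermediate
12 | {(1E)-4-[(1R,3R)-1,3-dimethyl-2-methylidenecyclohexyl]-2-methylbut-1-en-1-yl}dimethylalumane (not isolated) | C=C1[C@H](C)CCC[C@]1(C)CC/C(C)=C/[Al](C)C | intermediate
13 | lithium butyl{(1E)-4-[(1R,3R)-1,3-dimethyl-2-methylidenecyclohexyl]-2-methylbut-1-en-1-yl}dimethylaluminate (not isolated) | [Li+].C=C1[C@H](C)CCC[C@]1(C)CC/C(C)=C/[Al-](C)(C)CCCC | intermediate
14 | (2E)-5-[(1R,3R)-1,3-dimethyl-2-methylidenecyclohexyl]-3-methylpent-2-en-1-ol | C=C1[C@H](C)CCC[C@]1(C)CC/C(C)=C/CO | intermediate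
15 | (2E)-5-[(1R,3R)-1,3-dimethyl-2-methylidenecyclohexyl]-3-methylpent-2-enal | C=C1[C@H](C)CCC[C@]1(C)CC/C(C)=C/C=O | intermediate
16 | 2,5-dimethoxy-1,4-benzoquinone | COC1=CC(=O)C(OC)=CC1=O | starting material
17 | 2-hydroxy-5-methoxy-1,4-benzoquinone | COC1=CC(=O)C(O)=CC1=O | intermediate
18 | 3-{(2E)-5-[(1R,3R)-1,3-dimethyl-2-methylidenecyclohexyl]-3-methylpent-2-en-1-ylidene}-5-methoxycyclohex-5-ene-1,2,4-trione (not isolated; reacts as its O-protonated form) | C=C1[C@H](C)CCC[C@]1(C)CC/C(C)=C/C=C1C(=O)C(=O)C=C(OC)C1=O | intermediate
19 | (2S)-2-{2-[(1R,3R)-1,3-dimethyl-2-methylidenecyclohexyl]ethyl}-6-methoxy-2-methyl-2H-chromene-5,8-dione | C=C1[C@H](C)CCC[C@]1(C)CC[C@@]1(C)C=CC2=C(O1)C(=O)C=C(OC)C2=O | intermediate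
20 | (2S)-2-{2-[(1R,3R)-1,3-dimethyl-2-methylidenecyclohexyl]ethyl}-6-methoxy-2-methyl-2H-chromene-5,8-diol | C=C1[C@H](C)CCC[C@]1(C)CC[C@@]1(C)C=Cc2c(O)c(OC)cc(O)c2O1 | target

**Count and risks**

Total steps: 11. Longest linear sequence: 10 steps (steps 1 to 8, then 10 and 11); step 9 is a one-step side branch.

Step 10 is the riskiest step because it rests on a new method. The oxatriene may close outside the chiral ion pair, without facial bias, and the acid may isomerise the exocyclic alkene before the annulation is complete. The fallback uses known chemistry, sets out from 15 and 17 and comes back at 19. The ethylenediammonium diacetate-mediated Knoevenagel/oxa-6π annulation (CH2Cl2, rt, dark) should give 19 together with its C2 epimer (2R)-2-{2-[(1R,3R)-1,3-dimethyl-2-methylidenecyclohexyl]ethyl}-6-methoxy-2-methyl-2H-chromene-5,8-dione F1, without induction. The two are diastereomers and would be separated by preparative HPLC on a chiral stationary phase. F1 can be returned to the mixture by irradiation (photochemical ring opening to 18, thermal re-closure) and resubmitted, so the material is funnelled to 19.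

Step 6 may suffer sluggish carbonyl olefination at a ketone flanked by a quaternary and a tertiary carbon. Loss of the α-methyl configuration is possible if forcing conditions become necessary, and the acetylenic C–H may consume part of the reagent. The fallback sets out from 10 and comes back at 11 by a Peterson olefination. Me3SiCH2Li with CeCl3 (THF, −78 °C, a second equivalent for the alkyne C–H) should add without enolisation to give (2R,6R)-2-(but-3-yn-1-yl)-2,6-dimethyl-1-[(trimethylsilyl)methyl]cyclohexan-1-ol F2. KH in THF then effects syn-elimination to 11.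

Step 5 may give incomplete or diverted fragmentation of the hindered epoxy tosylhydrazone when the alkyne formed is terminal (hydrazone hydrolysis or Wharton-type side paths). The fallback sets out from 7 and comes back at 11, bypassing steps 4 to 6. Ozonolysis with oxidative work-up (O3, CH2Cl2/MeOH, −78 °C; then H2O2, HCO2H) should cleave ring B to 3-[(1R,3R)-1,3-dimethyl-2-oxocyclohexyl]propanoic acid F3. Me3SiCHN2 (MeOH/toluene) gives methyl 3-[(1R,3R)-1,3-dimethyl-2-oxocyclohexyl]propanoate F4. Ketone-selective methylenation (Zn, CH2Br2, TiCl4) gives methyl 3-[(1R,3R)-1,3-dimethyl-2-methylidenecyclohexyl]propanoate F5. i-Bu2AlH (CH2Cl2, −78 °C) gives 3-[(1R,3R)-1,3-dimethyl-2-methylidenecyclohexyl]propanal F6. Ohira–Bestmann homologation (dimethyl (1-diazo-2-oxopropyl)phosphonate, K2CO3, MeOH) then gives 11.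

Further compounds
F1 | step 10 | (2R)-2-{2-[(1R,3R)-1,3-dimethyl-2-methylidenecyclohexyl]ethyl}-6-methoxy-2-methyl-2H-chromene-5,8-dione | C=C1[C@H](C)CCC[C@]1(C)CC[C@]1(C)C=CC2=C(O1)C(=O)C=C(OC)C2=O
F2 | step 6 | (2R,6R)-2-(but-3-yn-1-yl)-2,6-dimethyl-1-[(trimethylsilyl)methyl]cyclohexan-1-ol (carbinol epimers) | C[Si](C)(C)CC1(O)[C@H](C)CCC[C@]1(C)CCC#C
F3 | step 5 | 3-[(1R,3R)-1,3-dimethyl-2-oxocyclohexyl]propanoic acid | O=C1[C@H](C)CCC[C@]1(C)CCC(=O)O
F4 | step 5 | methyl 3-[(1R,3R)-1,3-dimethyl-2-oxocyclohexyl]propanoate | O=C1[C@H](C)CCC[C@]1(C)CCC(=O)OC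
F5 | step 5 | methyl 3-[(1R,3R)-1,3-dimethyl-2-methylidenecyclohexyl]propanoate | C=C1[C@H](C)CCC[C@]1(C)CCC(=O)OC
F6 | step 5 | 3-[(1R,3R)-1,3-dimethyl-2-methylidenecyclohexyl]propanal | C=C1[C@H](C)CCC[C@]1(C)CCC=O
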